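With the seven-membered ring numbered C1 (acyloxy carbon), C2, C3 (C-methyl), C4, C5 (ketone), C6 (angular methyl), C10 (fusion CH) and the cyclopentane C6, C7, C8, C9 (carbinol), C10, the plan rests on removing C10. What remains, C1 to C6 carrying methyl at C3 and oxygen at C5, is a 2-silyloxy-4-methylphenyl ring bearing a three-carbon chain, C7, C8 and the C9 carbonyl. A chiral copper carbene at C10, from the terminal diazoketone, adds across the arene bond C6–C1 and the norcaradiene opens: one operation gives both bonds, both rings and the C10 stereocentre. The arene oxygen is carried as a silyl ether so that fluoride, not acid, later unmasks C5.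

Key step: step 5

Remark (assumption): the sense of induction of the copper–bis(oxazoline) catalyst on this substrate is assumed; the ligand is written as its (R,R) antipode and the mirror-image ligand would be taken if a first run gave the 8aS azulenone.

Convention: atom numbers are those of the first paragraph, with C11 for the carbon that becomes the C6 methyl group. β is the face of H10 and α the opposite face. TBS = tert-butyldimethylsilyl.

**Step 1**
Reactants: 1 2-hydroxy-4-methylbenzaldehyde
Product: 2 2-(TBS-oxy)-4-methylbenzaldehyde
Conditions: TBSCl, imidazole, DMF, rt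
Reagents that add atoms: tert-butyldimethylsilyl chloride, CC(C)(C)[Si](C)(C)Cl
Why: Silylation of a phenol with a silyl chloride and imidazole is routine, leaves the aldehyde untouched and puts a bulky, fluoride-labile group on the arene oxygen; no stereocentre is formed.

**Step 2**
Reactants: 2 2-(TBS-oxy)-4-methylbenzaldehyde; 3 benzyl (triphenylphosphoranylidene)acetate
Product: 4 benzyl (E)-3-[2-(TBS-oxy)-4-methylphenyl]prop-2-enoate
Conditions: toluene, 80 °C
Reagents that add atoms: none
Why: Wittig olefination with a stabilised ylide runs under neutral conditions that spare the aryl silyl ether and gives the E-cinnamate, and the benzyl ester lets the acid be released later by hydrogen instead of hydroxide.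

**Step 3**
Reactants: 4 benzyl (E)-3-[2-(TBS-oxy)-4-methylphenyl]prop-2-enoate
Product: 6 3-[2-(TBS-oxy)-4-methylphenyl]propanoic acid, via saturated benzyl ester 5 (not isolated)
Conditions: H2 (1 atm), 10% Pd/C, EtOAc, rt
Reagents that add atoms: none
Why: Catalytic hydrogenation saturates the conjugated C7=C8 bond and hydrogenolyses the benzyl ester in the same flask, which gives the free acid without a basic saponification that would endanger the aryl silyl ether.

**Step 4**
Reactants: 6 3-[2-(TBS-oxy)-4-methylphenyl]propanoic acid; 7 (trimethylsilyl)diazomethane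
Product: 9 1-diazo-4-[2-(TBS-oxy)-4-methylphenyl]butan-2-one, via acid chloride 8 (not isolated)
Conditions: (COCl)2, DMF (cat.), CH2Cl2, 0 °C to rt; evaporate; 7 (2 equiv), MeCN/THF, 0 °C to rt
Reagents that add atoms: none
Why: Chloride formation under Vilsmeier-type catalysis followed by C-acylation of the silyl diazomethane (the diazoketone stage of the Arndt–Eistert sequence) gives the terminal diazoketone, the C-silyl group leaving as Me3SiCl.

**Step 5**
Reactants: 9 1-diazo-4-[2-(TBS-oxy)-4-methylphenyl]butan-2-one
Product: 11 (8aR)-4-(TBS-oxy)-6-methyl-3,8a-dihydroazulen-1(2H)-one (route numbering: C9 ketone; C5=C6, C3=C4 and C1=C2 alkenes; H10 β), via norcaradiene 10 (not isolated)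
Conditions: CuCl (5 mol %), NaB[3,5-(CF3)2C6H3]4 (6 mol %), 2,2′-(propane-2,2-diyl)bis[(4R)-4-phenyl-4,5-dihydrooxazole] (6 mol %), CH2Cl2, 40 °C, slow addition of 9
Reagents that add atoms: none
Why: The cationic copper–bis(oxazoline) complex decomposes the diazoketone to an electrophilic copper carbene at C10, which cyclopropanates the C6–C1 π-bond of the tethered arene to norcaradiene 10; this opens by thermal disrotatory six-electron electrocyclic cleavage of the C6–C1 σ-bond to cycloheptatriene 11. The closest known reaction type is the enantioselective intramolecular Buchner reaction of 1-diazo-4-arylbutan-2-ones to 3,8a-dihydroazulen-1(2H)-ones under chiral copper or dirhodium catalysis. The cyclopentanone closes when the carbene carbon bonds to the ipso carbon C6 through the three-atom tether, and the seven-membered ring arises by ring expansion, the second carbene bond C10–C1 being made to the ortho carbon before the former aromatic bond C6–C1 is broken. C10 is the only stereocentre and is fixed by the chiral ligand, which decides from which enantiotopic face of the C6–C1 bond the carbene is delivered. The step needs addition on the unsubstituted ortho side, secured by the bulky silyloxy group on C5 that blocks the C6–C5 bond, and addition in preference to aromatic C–H insertion at C1, secured because C1 is meta to both donor groups and thus not activated. The product should be used at once and kept from acid and amine bases, because C10–H is α to the ketone and doubly allylic.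

**Step 6**
Reactants: 11 (8aR)-4-(TBS-oxy)-6-methyl-3,8a-dihydroazulen-1(2H)-one
Product: 12 (1R,8aR)-4-(TBS-oxy)-6-methyl-1-(propan-2-yl)-1,2,3,8a-tetrahydroazulen-1-ol (route numbering: C9 α-hydroxy, β-isopropyl; H10 β)
Conditions: iPrMgCl, CeCl3 (dried), THF, −78 °C; aq NH4Cl
Reagents that add atoms: isopropylmagnesium chloride, CC(C)[Mg]Cl
Why: Organocerium reagents add to easily enolised ketones without acting as bases or hydride donors (organocerium 1,2-addition), so the labile C10–H survives, and the isopropyl group should approach C9 from the β-face next to H10, away from the C10–C1 bond that flanks the α-face, which places the new hydroxyl α.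

**Step 7**
Reactants: 12 (1R,8aR)-4-(TBS-oxy)-6-methyl-1-(propan-2-yl)-1,2,3,8a-tetrahydroazulen-1-ol
Product: 13 siloxycyclopropane: 12 with a cyclopropane C5–C6–C11 in place of the C5=C6 bond, C11 on the α-face (cis to the C9 hydroxyl), C5 bearing the TBS-oxy group, C3=C4 and C1=C2 alkenes intact
Conditions: Et2Zn, CH2I2, CH2Cl2, −20 to 0 °C; pyridine, then aq NaHCO3
Reagents that add atoms: diiodomethane, ICI
Why: Hydroxyl-directed Simmons–Smith cyclopropanation: the zinc alkoxide formed at C9 delivers the methylene to the α-face of the silyl enol ether C5=C6, the most electron-rich of the three alkenes, so that the future C6 methyl carbon is set cis to the C9 oxygen and trans to H10.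

**Step 8**
Reactants: 13 siloxycyclopropane
Product: 15 trans-fused dienone (C5 ketone; C3=C4 and C1=C2 alkenes; C3 methyl; C6 α-methyl; C9 α-hydroxy and β-isopropyl; H10 β), via cyclopropanol 14 (not isolated)
Conditions: TBAF, wet THF, 0 °C; aq NH4Cl
Reagents that add atoms: none
Why: Fluoride cleaves the Si–O bond and the cyclopropanolate opens towards the primary carbon (base-mediated ring opening of a cyclopropanol to an α-methyl ketone), which turns C11 into the C6 methyl group with C6 unchanged and frees the C5 ketone in conjugation with the diene, without the acid that would drive a 1-dienyl-1-alkoxycyclopropane towards ring-expanded products and threaten the tertiary carbinol.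

**Step 9**
Reactants: 15 trans-fused dienone
Product: 16 C1–C2 α-epoxide of 15 (epoxide oxygen cis to the C9 hydroxyl and the C6 methyl, trans to H10; C3=C4–C5=O enone intact)
Conditions: VO(acac)2 (cat.), tBuOOH, CH2Cl2, rt to 40 °C
Reagents that add atoms: tert-butyl hydroperoxide, CC(C)(C)OO
Why: Vanadium-catalysed hydroxyl-directed epoxidation of a homoallylic alcohol: the C9 alkoxide, cis to C1 on the five-membered ring, carries the peroxide to the α-face of the remote C1=C2 bond and so sets C1, while the C3=C4 bond next to the ketone is too electron-poor for this electrophilic oxidant.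

**Step 10**
Reactants: 16 C1–C2 α-epoxide
Product: 17 (1R,6S,9R,10S)-diol enone (C1 α-hydroxy; C2 methylene; C3=C4–C5=O; C6 α-methyl; C9 α-hydroxy and β-isopropyl)
Conditions: Pd2(dba)3·CHCl3 (cat.), nBu3P, HCO2H, Et3N, 1,4-dioxane, rt
Reagents that add atoms: none
Why: Palladium-catalysed formate hydrogenolysis of an alkenyl oxirane (Tsuji–Trost-type allylic reduction): zerovalent palladium ionises the allylic C2–O bond and hydride from the formate is returned to C2, the allyl terminus remote from the carbonyl, which leaves the C3=C4 bond conjugated and the C1–O bond with its configuration untouched.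

**Step 11**
Reactants: 18 vanillic acid
Product: 20 4-(TBS-oxy)-3-methoxybenzoic acid, via bis-silylated vanillate 19 (not isolated)
Conditions: TBSCl (2.2 equiv), imidazole, DMF, rt; then AcOH/THF/H2O, rt
Reagents that add atoms: tert-butyldimethylsilyl chloride, CC(C)(C)[Si](C)(C)Cl
Why: Exhaustive silylation followed by mild hydrolysis of the far more labile silyl ester (selective silyl ester cleavage) leaves the phenol protected and the acid free.

**Step 12**
Reactants: 17 (1R,6S,9R,10S)-diol enone; 20 4-(TBS-oxy)-3-methoxybenzoic acid
Product: 21 C1 4-(TBS-oxy)-3-methoxybenzoate of 17 (the O-silylated target)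
Conditions: DCC, DMAP, CH2Cl2, 0 °C to rt
Reagents that add atoms: none
Why: Steglich esterification acylates the secondary C1 hydroxyl with retention, whereas the tertiary C9 hydroxyl is too hindered to react.

**Step 13**
Reactants: 21 C1 4-(TBS-oxy)-3-methoxybenzoate of 17
Product: 22 the target, (1R,6S,9R,10S) in route numbering
Conditions: TBAF, AcOH, THF, 0 °C
Reagents that add atoms: none
Why: Fluoride removes the aryl silyl ether quickly (fluoride desilylation), and the acetic acid buffer keeps the medium from becoming basic enough to eliminate the δ-acyloxy group of the enone or to cleave the ester.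

**Compound list**

1 | 2-hydroxy-4-methylbenzaldehyde | Cc1ccc(C=O)c(O)c1 | starting material
2 | 2-(TBS-oxy)-4-methylbenzaldehyde | Cc1ccc(C=O)c(O[Si](C)(C)C(C)(C)C)c1 | intermediate
3 | benzyl (triphenylphosphoranylidene)acetate | O=C(C=P(c1ccccc1)(c1ccccc1)c1ccccc1)OCc1ccccc1 | starting material
4 | benzyl (E)-3-[2-(TBS-oxy)-4-methylphenyl]prop-2-enoate | Cc1ccc(/C=C/C(=O)OCc2ccccc2)c(O[Si](C)(C)C(C)(C)C)c1 | intermediate
5 | benzyl 3-[2-(TBS-oxy)-4-methylphenyl]propanoate (not isolated) | Cc1ccc(CCC(=O)OCc2ccccc2)c(O[Si](C)(C)C(C)(C)C)c1 | intermediate
6 | 3-[2-(TBS-oxy)-4-methylphenyl]propanoic acid | Cc1ccc(CCC(=O)O)c(O[Si](C)(C)C(C)(C)C)c1 | intermediate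
7 | (trimethylsilyl)diazomethane | C[Si](C)(C)C=[N+]=[N-] | starting material
8 | 3-[2-(TBS-oxy)-4-methylphenyl]propanoyl chloride (not isolated) | Cc1ccc(CCC(=O)Cl)c(O[Si](C)(C)C(C)(C)C)c1 | intermediate
9 | 1-diazo-4-[2-(TBS-oxy)-4-methylphenyl]butan-2-one | Cc1ccc(CCC(=O)C=[N+]=[N-])c(O[Si](C)(C)C(C)(C)C)c1 | intermediate
10 | norcaradiene with cyclopropane C10–C6–C1, valence tautomer of 11 (not isolated) | O=C1CC[C@@]23C(O[Si](C)(C)C(C)(C)C)=CC(C)=C[C@@H]2[C@@H]13 | intermediate
11 | (8aR)-4-(TBS-oxy)-6-methyl-3,8a-dihydroazulen-1(2H)-one | CC(C)(C)[Si](C)(C)OC1=C2CCC(=O)[C@@H]2C=CC(C)=C1 | intermediate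
12 | (1R,8aR)-4-(TBS-oxy)-6-methyl-1-(propan-2-yl)-1,2,3,8a-tetrahydroazulen-1-ol | CC(C)[C@]1(O)CCC2=C(O[Si](C)(C)C(C)(C)C)C=C(C)C=C[C@@H]12 | intermediate
13 | siloxycyclopropane (C5–C6–C11 ring, C11 α) | CC(C)[C@]1(O)CC[C@@]23C[C@@]3(O[Si](C)(C)C(C)(C)C)C=C(C)C=C[C@@H]12 | intermediate
14 | cyclopropanol from 13 (not isolated) | CC(C)[C@]1(O)CC[C@@]23C[C@@]3(O)C=C(C)C=C[C@@H]12 | intermediate
15 | trans-fused dienone (C5 ketone, C3=C4, C1=C2, C6 α-methyl, C9 α-OH) | CC(C)[C@]1(O)CC[C@]2(C)C(=O)C=C(C)C=C[C@@H]12 | intermediate
16 | C1–C2 α-epoxide of 15 | CC(C)[C@]1(O)CC[C@]2(C)C(=O)C=C(C)[C@H]3O[C@H]3[C@@H]12 | intermediate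
17 | (1R,6S,9R,10S)-diol enone | CC(C)[C@]1(O)CC[C@]2(C)C(=O)C=C(C)C[C@@H](O)[C@@H]12 | intermediate
18 | vanillic acid | COc1cc(C(=O)O)ccc1O | starting material
19 | TBS 4-(TBS-oxy)-3-methoxybenzoate (not isolated) | COc1cc(C(=O)O[Si](C)(C)C(C)(C)C)ccc1O[Si](C)(C)C(C)(C)C | intermediate
20 | 4-(TBS-oxy)-3-methoxybenzoic acid | COc1cc(C(=O)O)ccc1O[Si](C)(C)C(C)(C)C | intermediate
21 | O-TBS-protected target | COc1cc(C(=O)O[C@@H]2CC(C)=CC(=O)[C@@]3(C)CC[C@@](O)(C(C)C)[C@H]23)ccc1O[Si](C)(C)C(C)(C)C | intermediate
22 | CNP0136950.1 | COc1cc(C(=O)O[C@@H]2CC(C)=CC(=O)[C@@]3(C)CC[C@@](O)(C(C)C)[C@H]23)ccc1O | target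

**Step count**

Total: 13 steps. Longest linear sequence: 12 steps (steps 1 to 10, 12 and 13); step 11 is a one-step side branch.

**Steps most likely to fail**

Step 5. The ligand may discriminate the two faces of the C6–C1 bond incompletely with the ortho-silyloxy arene, or the C10 configuration may erode by enolisation before the ketone is consumed. Fallback, setting out from 9: the ring expansion would be run without asymmetric induction using Rh2(OAc)4 (dirhodium tetraacetate) in CH2Cl2. This should give 10 together with the mirror-image norcaradiene F1 in the flask, and then 11 together with the (8aS)-azulenone F2. The conditions of step 6 would convert the racemate into 12 and the mirror-image carbinol F3. These are the first configurationally stable compounds and would be separated by preparative chromatography on a chiral stationary phase such as amylose tris(3,5-dimethylphenylcarbamate). The fallback returns to the route at 12.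

Step 7. Methylene transfer may go to the C1=C2 bond, which the zinc alkoxide can also reach, or to more than one alkene, or the Lewis-acidic zinc salts may degrade the silyl trienol ether. Fallback, setting out from 12: the methyl group would be introduced by enolate alkylation instead of carbenoid delivery. Anhydrous benzyltrimethylammonium fluoride and MeI in THF at −20 °C should release the benzyltrimethylammonium enolate F4 in the flask. Its only carbanionic position is C6, since the diene is cross-conjugated. Methylation is expected from the α-face, opposite the isopropyl group and H10. The fallback returns to the route at 15 and makes step 8 unnecessary.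

Step 9. Oxygen transfer to the electron-poor γ,δ-alkene may be slow, or delivery from the tertiary hydroxyl may be incomplete, so that the peroxide attacks from the β-face. Fallback, setting out from 15: epoxidation with mCPBA and NaHCO3 in CH2Cl2 would be accepted whatever its facial outcome, and the epoxides separated. Any 16 continues as planned. The β-epoxide F5 would be opened under the conditions of step 10 to the C1-epimeric diol enone F6. This would be esterified with acid 20 under Mitsunobu conditions (PPh3, DIAD, toluene, 0 °C to rt), so that C1 is set by inversion instead of directed delivery. The fallback returns to the route at 21.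

**Further compounds**

F1 | step 5 | mirror-image norcaradiene (enantiomer of 10) | O=C1CC[C@]23C(O[Si](C)(C)C(C)(C)C)=CC(C)=C[C@H]2[C@H]13
F2 | step 5 | (8aS)-azulenone (enantiomer of 11) | CC(C)(C)[Si](C)(C)OC1=C2CCC(=O)[C@H]2C=CC(C)=C1
F3 | step 5 | mirror-image carbinol (enantiomer of 12) | CC(C)[C@@]1(O)CCC2=C(O[Si](C)(C)C(C)(C)C)C=C(C)C=C[C@H]12
F4 | step 7 | benzyltrimethylammonium enolate of the C5 ketone | CC(C)[C@]1(O)CCC2=C([O-])C=C(C)C=C[C@@H]12.C[N+](C)(C)Cc1ccccc1
F5 | step 9 | C1–C2 β-epoxide of 15 | CC(C)[C@]1(O)CC[C@]2(C)C(=O)C=C(C)[C@@H]3O[C@@H]3[C@@H]12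
F6 | step 9 | C1-epimeric diol enone (1-epi-17) | CC(C)[C@]1(O)CC[C@]2(C)C(=O)C=C(C)C[C@H](O)[C@@H]12
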